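The cyclopentane (C1–C5) together with its exocyclic carbon C6 is a hidden p-menthane: in a six-membered ring C1–C2–C3–C4–C6–C5 the methyl carbon C1 and the isopropyl carbinol C4 stand para. (R)-Terpinen-4-ol thus supplies ten carbons and the C4 stereocentre. Everything rests on expelling C6 from this ring. Photochemical Wolff rearrangement of a monocyclic 2-diazo ketone shifts C4 from C6 to C5, contracts the cyclohexanone to the cyclopentane, delivers C6 as a ketene that is caught as a Weinreb amide, and sets C5, the ring-fusion CH wedged between the fully substituted C1 and C4, by kinetic protonation. Methallyl addition and ring-closing metathesis then close the cycloheptene.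

Key step: step 4

Numbering used throughout (daucane): C1 = quaternary ring-fusion carbon (CH3), C2 and C3 = cyclopentane CH2, C4 = C(OH)(isopropyl), C5 = ring-fusion CH, C6 = CH–O(acyl), C7 = CH2, C8 = C(CH3)=, C9 = =CH, C10 = CH2. In the target the C1 methyl, the C4 isopropyl and the C6 oxygen lie on one face. H5, the C4–OH and C10 lie on the other face.

Assumption: (R)-(−)-terpinen-4-ol is used as enantiopure commercial material. It is the only source of absolute configuration.

Step 1
Reactants: 1 (R)-(−)-terpinen-4-ol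
Product: 2 (6S)-6-hydroxy-3-methyl-6-(propan-2-yl)cyclohex-2-en-1-one
Conditions: Rh2(cap)4 (dirhodium tetracaprolactamate, 1 mol %), t-BuOOH (70 % aq., 5 equiv), K2CO3 (0.5 equiv), CH2Cl2, rt
Reagents that add atoms: tert-butyl hydroperoxide, CC(C)(C)OO
Why: Catalytic allylic C–H oxidation by a tert-butylperoxyl radical chain should oxidise the ring CH2 next to the =CH terminus (C6), as in other trisubstituted cyclohexenes, because the derived allyl radical is trapped at its secondary end, which gives the β-methyl enone and leaves the C4 stereocentre untouched (the descriptor changes only through priorities).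

Step 2
Reactants: 2 (6S)-6-hydroxy-3-methyl-6-(propan-2-yl)cyclohex-2-en-1-one; 3 allyltrimethylsilane
Product: 4 (2S,5R)-2-hydroxy-5-methyl-2-(propan-2-yl)-5-(prop-2-en-1-yl)cyclohexan-1-one (allyl cis to OH)
Conditions: TiCl4 (1.2 equiv), CH2Cl2, −78 °C, 15 min; then 3 (2 equiv), −78 to −40 °C; H2O
Reagents that add atoms: none
Why: In this Hosomi–Sakurai conjugate allylation the α'-hydroxy enone binds titanium as a five-membered alkoxide–carbonyl chelate that holds the C4–O bond in the enone plane and turns the isopropyl group axial, so chair-like axial attack on C1 comes from the face opposite isopropyl and sets C1 with allyl cis to OH.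

Step 3
Reactants: 4 (2S,5R)-2-hydroxy-5-methyl-2-(propan-2-yl)-5-(prop-2-en-1-yl)cyclohexan-1-one
Product: 6 (3R,6S)-2-diazo-6-hydroxy-3-methyl-6-(propan-2-yl)-3-(prop-2-en-1-yl)cyclohexan-1-one, via trifluoroacetyl ketone 5 (not isolated)
Conditions: LiN(SiMe3)2 (2.2 equiv), THF, −78 °C; CF3CO2CH2CF3 (1.3 equiv); 5 % aq. HCl work-up; crude 5, 4-acetamidobenzenesulfonyl azide (1.5 equiv), Et3N (1.5 equiv), H2O (1 equiv), MeCN, rt
Reagents that add atoms: 2,2,2-trifluoroethyl trifluoroacetate, O=C(OCC(F)(F)F)C(F)(F)F (CF3CO group of 5 only); 4-acetamidobenzenesulfonyl azide, CC(=O)Nc1ccc(cc1)S(=O)(=O)N=[N+]=[N-] (N2 of 6)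
Why: In this detrifluoroacetylative Regitz-type diazo transfer C5 is the only enolisable position of 4 because C4 is fully substituted, the second equivalent of base only parks the hydroxyl as its alkoxide, and activation as the trifluoroacetyl ketone lets the sulfonyl azide deliver N2 to this neopentyl carbon without making a stereocentre.

Step 4
Reactants: 6 (3R,6S)-2-diazo-6-hydroxy-3-methyl-6-(propan-2-yl)-3-(prop-2-en-1-yl)cyclohexan-1-one
Product: 9 (1R,2S,5R)-2-hydroxy-N-methoxy-N,5-dimethyl-2-(propan-2-yl)-5-(prop-2-en-1-yl)cyclopentane-1-carboxamide, via ketene 7 (not isolated), via amide enol 8 (not isolated)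
Conditions: hν (medium-pressure Hg lamp, Pyrex, λ > 300 nm), MeNH(OMe) (free base, 10 equiv), THF, 0 °C
Reagents that add atoms: N,O-dimethylhydroxylamine, CNOC
Why: Photolysis of the cyclic, s-Z-locked 2-diazo ketone expels N2 with a concerted 1,2-shift of C4 from the carbonyl carbon C6 to the diazo carbon C5 (Wolff rearrangement, the standard photochemical ring contraction of 2-diazocycloalkanones) and gives ketene 7. The cyclopentane C1–C2–C3–C4–C5 is therefore closed by a three-centre shift that makes C4–C5 as C4–C6 breaks, not by an exo or endo cyclisation, and C4 migrates with retention, so C1 and C4 are untouched. The amine adds to the ketene carbon to give amide enol 8, whose ketonisation creates the only new stereocentre, C5. The proton should reach C5 from the face that carries the C4–OH and the allyl CH2 on C1, because the other face is covered by the C4 isopropyl and C1 methyl groups, so C6 ends up cis to isopropyl and methyl, the kinetically set and less stable arrangement that the trans ring fusion needs. The step needs rearrangement to win over carbene O–H or C–H insertion, which the locked s-Z geometry secures, and external capture of the ketene to win over lactonisation by the C4–OH, which the large excess of the α-effect amine secures.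

Step 5
Reactants: 9 (1R,2S,5R)-2-hydroxy-N-methoxy-N,5-dimethyl-2-(propan-2-yl)-5-(prop-2-en-1-yl)cyclopentane-1-carboxamide; 10 (2-methylallyl)magnesium chloride
Product: 11 1-[(1R,2S,5R)-2-hydroxy-5-methyl-2-(propan-2-yl)-5-(prop-2-en-1-yl)cyclopentyl]-3-methylbut-3-en-1-one
Conditions: 10 (3 equiv, 0.5 M in THF), THF, −78 to 0 °C; cold 0.5 M aq. HCl
Reagents that add atoms: none
Why: In this Weinreb ketone synthesis the allylic Grignard reagent first deprotonates the hydroxyl and then adds once to give a chelated tetrahedral adduct that survives until the cold acidic quench, so the base-sensitive β,γ-unsaturated β'-hydroxy ketone is released only at work-up and C5 is not epimerised.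

Step 6
Reactants: 11 1-[(1R,2S,5R)-2-hydroxy-5-methyl-2-(propan-2-yl)-5-(prop-2-en-1-yl)cyclopentyl]-3-methylbut-3-en-1-one
Product: 12 (3S,3aR,8aR)-3-hydroxy-6,8a-dimethyl-3-(propan-2-yl)-2,3,3a,5,8,8a-hexahydroazulen-4(1H)-one
Conditions: second-generation Grubbs catalyst RuCl2(=CHPh)(PCy3)(H2IMes) (5 mol %), 1,4-benzoquinone (10 mol %), CH2Cl2 (2 mM), 40 °C
Reagents that add atoms: none
Why: Ring-closing metathesis of the monosubstituted allyl alkene and the 1,1-disubstituted methallyl alkene gives the trisubstituted C8=C9 bond of the cycloheptene, the trans arrangement of the two arms on C1 and C5 is carried into the trans ring fusion, and benzoquinone suppresses ruthenium hydride isomerisation of the β,γ-enone.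

Step 7
Reactants: 12 (3S,3aR,8aR)-3-hydroxy-6,8a-dimethyl-3-(propan-2-yl)-2,3,3a,5,8,8a-hexahydroazulen-4(1H)-one
Product: 13 (3S,3aS,4R,8aR)-6,8a-dimethyl-3-(propan-2-yl)-1,2,3,3a,4,5,8,8a-octahydroazulene-3,4-diol
Conditions: Me4N[BH(OAc)3] (5 equiv), MeCN/AcOH 1:1, −30 to 0 °C; H2O
Reagents that add atoms: none
Why: In this hydroxyl-directed reduction of the Evans–Saksena type the C4–OH exchanges onto boron and hands hydride to the C6 carbonyl from its own face, which is also the open face opposite the C1 methyl and C4 isopropyl groups, so the C6–OH ends up anti to the C4–OH and cis to the methyl group, while the acidic medium avoids retro-aldol cleavage and enone conjugation.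

Step 8
Reactants: 13 (3S,3aS,4R,8aR)-6,8a-dimethyl-3-(propan-2-yl)-1,2,3,3a,4,5,8,8a-octahydroazulene-3,4-diol; 14 4-acetoxybenzoic acid
Product: 15 (3S,3aS,4R,8aR)-3-hydroxy-6,8a-dimethyl-3-(propan-2-yl)-1,2,3,3a,4,5,8,8a-octahydroazulen-4-yl 4-acetoxybenzoate
Conditions: 14 (1.5 equiv), DCC (1.5 equiv), DMAP (0.3 equiv), toluene, 60 °C
Reagents that add atoms: none
Why: In this Steglich esterification only the secondary C6–OH is acylated because the tertiary C4–OH next to isopropyl is inert to the acylpyridinium species, and C6 keeps its configuration since its C–O bond is not broken.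

Step 9
Reactants: 15 (3S,3aS,4R,8aR)-3-hydroxy-6,8a-dimethyl-3-(propan-2-yl)-1,2,3,3a,4,5,8,8a-octahydroazulen-4-yl 4-acetoxybenzoate
Product: 16 (3S,3aS,4R,8aR)-3-hydroxy-6,8a-dimethyl-3-(propan-2-yl)-1,2,3,3a,4,5,8,8a-octahydroazulen-4-yl 4-hydroxybenzoate (target)
Conditions: pyrrolidine (3 equiv), CH2Cl2, 0 °C to rt
Reagents that add atoms: none
Why: In this chemoselective aminolysis the phenyl acetate is a far better acyl donor than the hindered secondary alkyl benzoate, so pyrrolidine removes only the acetyl group.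

Compound list
1 | (R)-(−)-terpinen-4-ol, (1R)-4-methyl-1-(propan-2-yl)cyclohex-3-en-1-ol | CC1=CC[C@@](O)(C(C)C)CC1 | starting material
2 | (6S)-6-hydroxy-3-methyl-6-(propan-2-yl)cyclohex-2-en-1-one | CC1=CC(=O)[C@@](O)(C(C)C)CC1 | intermediate
3 | allyltrimethylsilane | C=CC[Si](C)(C)C | starting material
4 | (2S,5R)-2-hydroxy-5-methyl-2-(propan-2-yl)-5-(prop-2-en-1-yl)cyclohexan-1-one | C=CC[C@@]1(C)CC[C@](O)(C(C)C)C(=O)C1 | intermediate
5 | (2S,5R)-2-hydroxy-5-methyl-2-(propan-2-yl)-5-(prop-2-en-1-yl)-6-(trifluoroacetyl)cyclohexan-1-one (C6 unassigned, largely enol) | C=CC[C@@]1(C)CC[C@](O)(C(C)C)C(=O)C1C(=O)C(F)(F)F | intermediate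
6 | (3R,6S)-2-diazo-6-hydroxy-3-methyl-6-(propan-2-yl)-3-(prop-2-en-1-yl)cyclohexan-1-one | C=CC[C@@]1(C)CC[C@](O)(C(C)C)C(=O)C1=[N+]=[N-] | intermediate
7 | [(2S,5R)-2-hydroxy-5-methyl-2-(propan-2-yl)-5-(prop-2-en-1-yl)cyclopentylidene]methanone (ketene) | C=CC[C@@]1(C)CC[C@](O)(C(C)C)C1=C=O | intermediate
8 | enol of amide 9 (C5=C6 double bond, geometry unassigned) | C=CC[C@@]1(C)CC[C@](O)(C(C)C)C1=C(O)N(C)OC | intermediate
9 | (1R,2S,5R)-2-hydroxy-N-methoxy-N,5-dimethyl-2-(propan-2-yl)-5-(prop-2-en-1-yl)cyclopentane-1-carboxamide | C=CC[C@@]1(C)CC[C@](O)(C(C)C)[C@@H]1C(=O)N(C)OC | intermediate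
10 | (2-methylallyl)magnesium chloride | CC(=C)C[Mg]Cl | starting material
11 | 1-[(1R,2S,5R)-2-hydroxy-5-methyl-2-(propan-2-yl)-5-(prop-2-en-1-yl)cyclopentyl]-3-methylbut-3-en-1-one | C=CC[C@@]1(C)CC[C@](O)(C(C)C)[C@@H]1C(=O)CC(C)=C | intermediate
12 | (3S,3aR,8aR)-3-hydroxy-6,8a-dimethyl-3-(propan-2-yl)-2,3,3a,5,8,8a-hexahydroazulen-4(1H)-one | CC1=CC[C@@]2(C)CC[C@](O)(C(C)C)[C@@H]2C(=O)C1 | intermediate
13 | (3S,3aS,4R,8aR)-6,8a-dimethyl-3-(propan-2-yl)-1,2,3,3a,4,5,8,8a-octahydroazulene-3,4-diol | CC1=CC[C@@]2(C)CC[C@](O)(C(C)C)[C@@H]2[C@H](O)C1 | intermediate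
14 | 4-acetoxybenzoic acid | CC(=O)Oc1ccc(cc1)C(=O)O | starting material
15 | (3S,3aS,4R,8aR)-3-hydroxy-6,8a-dimethyl-3-(propan-2-yl)-1,2,3,3a,4,5,8,8a-octahydroazulen-4-yl 4-acetoxybenzoate | CC1=CC[C@@]2(C)CC[C@](O)(C(C)C)[C@@H]2[C@H](OC(=O)c2ccc(OC(C)=O)cc2)C1 | intermediate
16 | (3S,3aS,4R,8aR)-3-hydroxy-6,8a-dimethyl-3-(propan-2-yl)-1,2,3,3a,4,5,8,8a-octahydroazulen-4-yl 4-hydroxybenzoate | CC1=CC[C@@]2(C)CC[C@](O)(C(C)C)[C@@H]2[C@H](OC(=O)c2ccc(O)cc2)C1 | target

Total step count: 9. Longest linear sequence: 9 steps (from 1).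

Steps most likely to fail

Step 4. The ketonisation of enol 8 may show poor facial selectivity. The neighbouring C4 hydroxyl may also capture the ketene before the amine does, which would place C6 on the wrong face of C5. The fallback sets out from 6 and comes back at 9, and it separates ring contraction from control of C5. Irradiation of 6 in methanol gives methyl (2S,5R)-2-hydroxy-5-methyl-2-(propan-2-yl)-5-(prop-2-en-1-yl)cyclopentane-1-carboxylate as a C1 epimer mixture F1. LiN(iPr)2 (3 equiv, THF, −78 °C) converts both epimers into one alkoxide–ester enolate. A quench with the bulky acid 2,6-di-tert-butyl-4-methylphenol should protonate this enolate from the open face, a stereoconvergent correction that gives methyl (1R,2S,5R)-2-hydroxy-5-methyl-2-(propan-2-yl)-5-(prop-2-en-1-yl)cyclopentane-1-carboxylate F2. AlMe3 and MeNH(OMe)·HCl (CH2Cl2, 0 °C to rt) then turn F2 into 9.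

Step 2. Reaction through the non-chelated conformer (isopropyl equatorial) would reverse the facial selectivity at C1. The fallback sets out from 2 and comes back at 4. The allyl group is first bound to C6 and then moved to C1 across the same face. Allylmagnesium bromide (2.5 equiv, THF, −78 °C) adds 1,2 to the magnesium chelate of 2 from the face opposite isopropyl and gives the trans-diol (1S,2R)-4-methyl-1-(propan-2-yl)-2-(prop-2-en-1-yl)cyclohex-3-ene-1,2-diol F3. KH and 18-crown-6 (THF, 0 °C to rt) trigger the anionic oxy-Cope rearrangement. This shift is suprafacial on the ring, so it carries the allyl group from C6 to C1 on the face of the C4–OH. It returns the C6 ketone as its enolate, which gives 4 on protonation.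

Step 1. Hydrogen abstraction at the C2 methylene or at the C1 methyl group would erode site selectivity. The fallback sets out from 1 and comes back at 2. It brings oxygen to C6 by a relay of polar steps.
- VO(acac)2 and t-BuOOH (CH2Cl2, 0 °C) epoxidise 1 on the hydroxyl face to the cis-1,2-epoxide of terpinen-4-ol F4.
- PhSeNa (from PhSeSePh and NaBH4, EtOH) opens the epoxide at the secondary carbon C5 to the trans hydroxy phenyl selenide F5.
- H2O2 gives the selenoxide F6, which can eliminate only toward C6 and gives the cis-p-menth-2-ene-1,4-diol F7.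
- Pyridinium chlorochromate, C5H5NH[CrO3Cl] (CH2Cl2, rt), effects the Babler–Dauben oxidative transposition through the less hindered methyl carbinol (C1–OH to C6=O) and gives 2.

Further compounds
F1 | step 4 | methyl (2S,5R)-2-hydroxy-5-methyl-2-(propan-2-yl)-5-(prop-2-en-1-yl)cyclopentane-1-carboxylate, C1 epimer mixture | C=CC[C@@]1(C)CC[C@](O)(C(C)C)C1C(=O)OC
F2 | step 4 | methyl (1R,2S,5R)-2-hydroxy-5-methyl-2-(propan-2-yl)-5-(prop-2-en-1-yl)cyclopentane-1-carboxylate | C=CC[C@@]1(C)CC[C@](O)(C(C)C)[C@@H]1C(=O)OC
F3 | step 2 | (1S,2R)-4-methyl-1-(propan-2-yl)-2-(prop-2-en-1-yl)cyclohex-3-ene-1,2-diol | CC1=C[C@](O)(CC=C)[C@@](O)(C(C)C)CC1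
F4 | step 1 | cis-1,2-epoxide of terpinen-4-ol (oxirane oxygen on the face of the OH) | C[C@]12CC[C@](O)(C(C)C)C[C@H]1O2
F5 | step 1 | trans hydroxy phenyl selenide (SePh on C5, both OH groups on the opposite face) | C[C@]1(O)CC[C@](O)(C(C)C)C[C@@H]1[Se]c1ccccc1
F6 | step 1 | selenoxide of F5 | C[C@]1(O)CC[C@](O)(C(C)C)C[C@@H]1[Se](=O)c1ccccc1
F7 | step 1 | cis-p-menth-2-ene-1,4-diol | C[C@]1(O)CC[C@](O)(C(C)C)C=C1
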